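Ring numbering: N1, C2 (nonyl), C3, C4 (C=O), N5, C6 to C8, N9, C10 to C13, N14, C15 to C17. Only C2, C3 and C4 separate N1 from N5. A temporary N1–N5 bond therefore folds the β-amino amide into a pyrazolidin-3-one and makes the inert lactam N5–H an acidic hydrazide N–H. In the key step this nitrogen displaces a primary mesylate at C6. N5–C6 forms, and the new 14-membered ring shares the N1–N5 edge with the five-membered ring. Reductive scission of that edge then leaves the 17-membered lactam. The precursor is a (5R)-5-nonylpyrazolidin-3-one whose N1 carries the whole C17-to-C6 chain, N14 and N9 being tosylamides.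

Key step: step 8

Design remark: N9 and N14 are carried as tosylamides rather than carbamates.
- A carbamate carbonyl three carbons from the C6 mesylate can attack it (6-exo-tet) and end as a 1,3-oxazinan-2-one. That drain is unimolecular, so dilution cannot suppress it while the slow macrocyclisation runs.
- A tosylamide offers no such nucleophile and allows exactly one alkylation per nitrogen during chain assembly.
- It binds Mg more weakly than a carbamate.
- It leaves in the same reduction that breaks N1–N5.

Assumption: the ligand enantiomer named in step 6 is taken to leave open the Re face of the β-carbon, which is the face that leads to (R). Both ligand enantiomers are commercial, so the antipode is used if a trial run shows the opposite sense.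

Step 1
Reactants: 1 putrescine (butane-1,4-diamine)
Product: 2 N,N'-ditosylputrescine [N,N'-(butane-1,4-diyl)bis(4-methylbenzenesulfonamide)]
Conditions: TsCl (2.1 equiv), NaOH, H2O/Et2O, 0 °C to rt
Reagents that add atoms: 4-toluenesulfonyl chloride, Cc1ccc(cc1)S(=O)(=O)Cl
Why: Schotten–Baumann N-sulfonylation converts both primary amines into N–H acidic tosylamides, which sets up exactly one alkylation per nitrogen and avoids the over-alkylation that direct hydroxypropylation of the free diamine would bring.

Step 2
Reactants: 2 N,N'-ditosylputrescine; 3 3-bromopropan-1-ol (2.5 equiv)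
Product: 4 N,N'-(butane-1,4-diyl)bis[N-(3-hydroxypropyl)-4-methylbenzenesulfonamide] (ditosyl diol)
Conditions: K2CO3, DMF, 70 °C
Reagents that add atoms: none
Why: SN2 N-alkylation of sulfonamide anions: K2CO3 ionises only the tosylamide N–H, each nitrogen has a single site to fill, and the hydroxyl groups of 3 and 4 stay un-ionised and unreactive.

Step 3
Reactants: 4 ditosyl diol
Product: 5 3-[{4-[(3-hydroxypropyl)(tosyl)amino]butyl}(tosyl)amino]propyl methanesulfonate (mono-mesylate)
Conditions: MsCl (0.9 equiv, slow addition), Et3N, CH2Cl2, −10 °C
Reagents that add atoms: methanesulfonyl chloride, CS(=O)(=O)Cl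
Why: Statistical mono-O-sulfonylation of a symmetric diol with two remote, independent hydroxyls: a deficit of MsCl favours the mono-ester, the three components differ enough in polarity for separation on silica, and recovered 4 is recycled.

Step 4
Reactants: 5 mono-mesylate; 6 hydrazine (as monohydrate, 20 equiv)
Product: 7 N-(3-hydrazinylpropyl)-N'-(3-hydroxypropyl)-N,N'-ditosylbutane-1,4-diamine
Conditions: N2H4·H2O, EtOH, 70 °C
Reagents that add atoms: none
Why: SN2 alkylation of hydrazine, in which the large excess suppresses double alkylation, the tosylamides and free alcohol are inert, and thorough removal of surplus hydrazine (toluene azeotrope, aqueous wash) protects step 6 from an achiral competitor.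

Step 5
Reactants: 8 (E)-dodec-2-enoic acid; 9 benzamide
Product: 11 N-[(E)-dodec-2-enoyl]benzamide, via (E)-dodec-2-enoyl chloride 10 (not isolated)
Conditions: (COCl)2, cat. DMF, CH2Cl2, 0 °C to rt, concentrate; then 9, NaH (2.1 equiv), THF, 0 °C; dilute HCl work-up
Reagents that add atoms: oxalyl chloride, O=C(Cl)C(=O)Cl (supplies the chlorine of 10 only)
Why: Acid chloride formation followed by N-acylation of the amide anion gives the acyclic imide; the second equivalent of base takes up the acidic imide N–H as it forms, and fast acylation at 0 °C leaves the E-alkene conjugated.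

Step 6
Reactants: 7 hydrazino alcohol; 11 N-[(E)-dodec-2-enoyl]benzamide
Product: 13 (5R)-1-{3-[{4-[(3-hydroxypropyl)(tosyl)amino]butyl}(tosyl)amino]propyl}-5-nonylpyrazolidin-3-one, via β-hydrazino imide adduct 12 (not isolated)
Conditions: Mg(NTf2)2 (30 mol %), (3aS,3a'S,8aR,8a'R)-2,2'-(cyclopropane-1,1-diyl)bis(3a,8a-dihydro-8H-indeno[1,2-d]oxazole) (33 mol %), 4 Å MS, CH2Cl2, −40 °C, then rt
Reagents that add atoms: none
Why: Chiral Lewis acid catalysed aza-Michael addition with in situ cyclisation, a known route from primary-alkyl hydrazines and enoyl imides to 1,5-disubstituted pyrazolidin-3-ones: the imide chelates Mg through both carbonyls, the bis(oxazoline) leaves the Re face of the β-carbon open, the more nucleophilic alkylated nitrogen adds there and sets C2 as R, and the NH2 group then attacks the enoyl carbonyl (5-exo-trig acyl substitution) and expels benzamide.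

Step 7
Reactants: 13 pyrazolidinone alcohol
Product: 14 3-[{4-[{3-[(5R)-5-nonyl-3-oxopyrazolidin-1-yl]propyl}(tosyl)amino]butyl}(tosyl)amino]propyl methanesulfonate
Conditions: MsCl (1.05 equiv), Et3N, CH2Cl2, −20 °C
Reagents that add atoms: methanesulfonyl chloride, CS(=O)(=O)Cl
Why: O-mesylation of a primary alcohol, which at low temperature with one equivalent of MsCl is much faster than sulfonylation of the un-ionised hydrazide N–H, while N1, N9 and N14 carry no N–H at all; 14 is used at once.

Step 8
Reactants: 14 pyrazolidinone mesylate
Product: 15 (17R)-17-nonyl-5,10-ditosyl-1,5,10,14-tetraazabicyclo[12.3.0]heptadecan-15-one (the N9,N14-ditosyl bicycle with N1 bonded to N5)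
Conditions: Cs2CO3 (5 equiv), DMF, 60 °C, syringe-pump addition of 14 over 12 h to a final concentration of about 1 mM
Reagents that add atoms: none
Why: Cs2CO3 ionises the hydrazide N5–H of the pyrazolidinone, which it could not do to an ordinary secondary lactam, and the nitrogen of this anion displaces the primary mesylate at C6 by SN2 to form N5–C6. The closest known reaction types are the base-mediated N2-alkylation of 1-substituted pyrazolidin-3-ones with primary halides or sulfonates and cesium-assisted macrocyclic N-alkylation; the intramolecular 14-membered version extends these in ring size only and is where the route carries its risk. The single ring formed (N5, C6 to C8, N9, C10 to C13, N14, C15 to C17, N1) closes in a 14-exo-tet mode and shares the N1–N5 bond with the five-membered ring. No stereocentre is created, and C2 is safe because the β-amino carbonyl unit is held in the small ring and the anionic hydrazide resists α-deprotonation and retro-Michael opening. Ring closure is favoured over oligomer growth by slow addition at high dilution, by the N1–N5 junction that points both chain ends to the same side and by the two tosylamide turns; N-alkylation is favoured over O-alkylation by the loose cesium ion pair in DMF, by the smaller ring (14 against 16 atoms) and by retention of the amide. Nothing else competes, since N1 is fully substituted, N9 and N14 are sulfonamides without N–H, and a sulfonyl group cannot reach C6 as a carbamate carbonyl could.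

Step 9
Reactants: 15 ditosyl bicycle
Product: 16 (2R)-2-nonyl-1,5,9,14-tetraazacycloheptadecan-4-one (target)
Conditions: Na (excess), NH3(l)/THF, −78 °C to −33 °C; then solid NH4Cl
Reagents that add atoms: none
Why: Dissolving-metal reduction: electron transfer into the acyl hydrazide breaks N1–N5, the known ring expansion of bicyclic pyrazolidinones, and electron transfer into the two arenesulfonyl groups breaks both S–N bonds, while the lactam is shielded as its anion and the non-benzylic C2–N1 bond and the C2 configuration are untouched.

Compound list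
1 | putrescine (butane-1,4-diamine) | NCCCCN | starting material
2 | N,N'-ditosylputrescine | Cc1ccc(cc1)S(=O)(=O)NCCCCNS(=O)(=O)c1ccc(C)cc1 | intermediate
3 | 3-bromopropan-1-ol | OCCCBr | starting material
4 | N,N'-(butane-1,4-diyl)bis[N-(3-hydroxypropyl)-4-methylbenzenesulfonamide] | OCCCN(S(=O)(=O)c1ccc(C)cc1)CCCCN(S(=O)(=O)c1ccc(C)cc1)CCCO | intermediate
5 | mono-mesylate of 4 | CS(=O)(=O)OCCCN(S(=O)(=O)c1ccc(C)cc1)CCCCN(S(=O)(=O)c1ccc(C)cc1)CCCO | intermediate
6 | hydrazine (used as monohydrate) | NN | starting material
7 | N-(3-hydrazinylpropyl)-N'-(3-hydroxypropyl)-N,N'-ditosylbutane-1,4-diamine | NNCCCN(S(=O)(=O)c1ccc(C)cc1)CCCCN(S(=O)(=O)c1ccc(C)cc1)CCCO | intermediate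
8 | (E)-dodec-2-enoic acid | CCCCCCCCC/C=C/C(=O)O | starting material
9 | benzamide | NC(=O)c1ccccc1 | starting material
10 | (E)-dodec-2-enoyl chloride (not isolated) | CCCCCCCCC/C=C/C(=O)Cl | intermediate
11 | N-[(E)-dodec-2-enoyl]benzamide | CCCCCCCCC/C=C/C(=O)NC(=O)c1ccccc1 | intermediate
12 | N-benzoyl-(3R)-3-(1-alkylhydrazinyl)dodecanamide, alkyl being the ditosyl hydroxy chain of 7 (not isolated) | CCCCCCCCC[C@H](CC(=O)NC(=O)c1ccccc1)N(N)CCCN(S(=O)(=O)c1ccc(C)cc1)CCCCN(S(=O)(=O)c1ccc(C)cc1)CCCO | intermediate
13 | (5R)-5-nonylpyrazolidin-3-one carrying the ditosyl hydroxy chain on N1 | CCCCCCCCC[C@@H]1CC(=O)NN1CCCN(S(=O)(=O)c2ccc(C)cc2)CCCCN(S(=O)(=O)c2ccc(C)cc2)CCCO | intermediate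
14 | mesylate of 13 (key-step precursor) | CCCCCCCCC[C@@H]1CC(=O)NN1CCCN(S(=O)(=O)c2ccc(C)cc2)CCCCN(S(=O)(=O)c2ccc(C)cc2)CCCOS(C)(=O)=O | intermediate
15 | (17R)-17-nonyl-5,10-ditosyl-1,5,10,14-tetraazabicyclo[12.3.0]heptadecan-15-one (key-step product) | CCCCCCCCC[C@@H]1CC(=O)N2CCCN(S(=O)(=O)c3ccc(C)cc3)CCCCN(S(=O)(=O)c3ccc(C)cc3)CCCN12 | intermediate
16 | (2R)-2-nonyl-1,5,9,14-tetraazacycloheptadecan-4-one | CCCCCCCCC[C@@H]1CC(=O)NCCCNCCCCNCCCN1 | target

Total step count: 9. Longest linear sequence: 8 steps (1, 2, 3, 4, 6, 7, 8, 9).

Steps most likely to fail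

1. Step 8.
- Risk: intermolecular alkylation (oligomer growth) may outpace the 14-membered closure, or alkylation may occur at the hydrazide oxygen.
- Fallback: N5–C6 is made first in an ordinary intermolecular alkylation. The macrocycle is then closed at the sulfonamide nitrogens by a two-component Richman–Atkins cyclisation. It sets out from 11 (partners 2, 3 and 6) and comes back at 15.
- Course: compound 3 with excess 6 in EtOH should give 3-hydrazinylpropan-1-ol F1. F1 and 11 under the catalyst of step 6 should give (5R)-1-(3-hydroxypropyl)-5-nonylpyrazolidin-3-one F2. Alkylation of its hydrazide nitrogen with 3 (Cs2CO3, DMF) should give (5R)-1,2-bis(3-hydroxypropyl)-5-nonylpyrazolidin-3-one F3. MsCl and Et3N convert this into the bis-mesylate F4. F4 and 2 with Cs2CO3 in DMF at 80 °C form N9–C8 and N14–C15 and deliver 15. Because 2 is symmetric, there is no orientation problem.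

2. Step 6.
- Risk: facial selectivity may be poor, through uncatalysed background addition or through the hydroxyl and hydrazine groups competing for Mg. Attack through the unsubstituted nitrogen, or acyl transfer to it before conjugate addition, is also possible.
- Fallback: resolution replaces asymmetric catalysis. It sets out from 7 and 8 and comes back at 13.
- Course: Fischer esterification of 8 (MeOH, cat. H2SO4) gives methyl (E)-dodec-2-enoate F5. Heating 7 with F5 in EtOH, the classical hydrazine-plus-enoate pyrazolidinone synthesis, should give the racemic pyrazolidinone alcohol F6. Preparative chromatography on a polysaccharide chiral stationary phase separates 13 from its (5S)-enantiomer F7.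

3. Step 9.
- Risk: one of the three bonds may be cleaved incompletely, or the very polar tetraamine may be lost during separation from the inorganic salts.
- Fallback: the operation is split so that each cleavage can be followed, with a lipophilic intermediate purified in between. It sets out from 15 and comes back at 16.
- Course: SmI2 in THF/MeOH cleaves only N1–N5 and should give (2R)-2-nonyl-9,14-ditosyl-1,5,9,14-tetraazacycloheptadecan-4-one F8, which is purified on silica. Sodium naphthalenide in DME at −78 °C then removes both tosyl groups to give 16, taken up on an acidic ion-exchange resin and released with aqueous ammonia.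

Further compounds
F1 | step 8 | 3-hydrazinylpropan-1-ol | NNCCCO
F2 | step 8 | (5R)-1-(3-hydroxypropyl)-5-nonylpyrazolidin-3-one | CCCCCCCCC[C@@H]1CC(=O)NN1CCCO
F3 | step 8 | (5R)-1,2-bis(3-hydroxypropyl)-5-nonylpyrazolidin-3-one | CCCCCCCCC[C@@H]1CC(=O)N(CCCO)N1CCCO
F4 | step 8 | (5R)-1,2-bis(3-mesyloxypropyl)-5-nonylpyrazolidin-3-one | CCCCCCCCC[C@@H]1CC(=O)N(CCCOS(C)(=O)=O)N1CCCOS(C)(=O)=O
F5 | step 6 | methyl (E)-dodec-2-enoate | CCCCCCCCC/C=C/C(=O)OC
F6 | step 6 | racemic form of 13 | CCCCCCCCCC1CC(=O)NN1CCCN(S(=O)(=O)c2ccc(C)cc2)CCCCN(S(=O)(=O)c2ccc(C)cc2)CCCO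
F7 | step 6 | (5S)-enantiomer of 13 | CCCCCCCCC[C@H]1CC(=O)NN1CCCN(S(=O)(=O)c2ccc(C)cc2)CCCCN(S(=O)(=O)c2ccc(C)cc2)CCCO
F8 | step 9 | (2R)-2-nonyl-9,14-ditosyl-1,5,9,14-tetraazacycloheptadecan-4-one | CCCCCCCCC[C@@H]1CC(=O)NCCCN(S(=O)(=O)c2ccc(C)cc2)CCCCN(S(=O)(=O)c2ccc(C)cc2)CCCN1
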